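**Retrosynthetic overview**
- Feature: ring B is a 1,4-phenylene that carries only the ether oxygen to ring A (the O on C-5 of the trioxygenated ring) and, para to it, the two-carbon chain to ring C. With a C=O on the benzylic carbon, this is the arene that a 5-acyl-2-pyrone and an aryloxyacetylene give after [4+2] addition and loss of CO2.
- Key disconnection: the two ring-B C–C bonds that start at the former alkyne carbons are cut together (O-bearing carbon to pyrone C3, terminal CH to pyrone C6). This opens ring B and the 18-membered ring to the open chain 24, a ring-A ethynyl ether linked through rings D and C to a coumaloyl ketone.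
- 24 comes from a ring-C benzylzinc and coumaloyl chloride; the ethynyl ether from the ring-A phenol via its 1,2-dichlorovinyl ether; the C–O–D ether from SNAr on 3-benzyloxy-2-fluorobenzaldehyde; the (S)-carbinol between rings A and D from asymmetric transfer hydrogenation of a deoxybenzoin made by decarboxylative Claisen condensation.
- Ring order: A, C and D are bought as benzene rings; ring B and the macrocycle form together in step 16; ketone removal, desilylation and one hydrogenolysis finish.

Key step: step 16

Remark: 2-fluoro-3-hydroxybenzaldehyde is taken as a catalogue compound, and the ring-A catechol is carried as a diphenylmethylene ketal so that one final hydrogenolysis frees all four phenols.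

Step 1
Reactants: 1 methyl gallate
Product: 2 methyl 7-hydroxy-2,2-diphenyl-1,3-benzodioxole-5-carboxylate
Conditions: Ph2CCl2, neat, 170 °C
Reagents that add atoms: dichlorodiphenylmethane, ClC(Cl)(c1ccccc1)c1ccccc1
Why: Catechol ketalisation, in which the gem-dichloride can bridge only two adjacent phenols as a five-membered diphenylmethylene ketal, so one outer hydroxyl of the gallate stays free and the ketal can later be removed by hydrogenolysis.

Step 2
Reactants: 2 methyl 7-hydroxy-2,2-diphenyl-1,3-benzodioxole-5-carboxylate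
Product: 3 methyl 7-(allyloxy)-2,2-diphenyl-1,3-benzodioxole-5-carboxylate
Conditions: allyl bromide, K2CO3, DMF, 40 °C
Reagents that add atoms: allyl bromide, C=CCBr
Why: Williamson ether synthesis on the only free phenol; the allyl group is inert to amide bases, hydride transfer and silylation and is later removed by Pd(0) without touching ketal, silyl or benzyl groups.

Step 3
Reactants: 4 3-hydroxyphenylacetic acid
Product: 6 [3-(tert-butyldimethylsilyloxy)phenyl]acetic acid, via bis-silyl derivative 5 (not isolated)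
Conditions: TBSCl (2.3 equiv), imidazole, DMF, rt; then AcOH–THF–H2O, rt
Reagents that add atoms: tert-butyldimethylsilyl chloride, CC(C)(C)[Si](C)(C)Cl
Why: Silylation of phenol and acid followed by selective hydrolysis of the far more labile silyl ester gives the phenol-protected acid needed for enediolate formation.

Step 4
Reactants: 6 [3-(tert-butyldimethylsilyloxy)phenyl]acetic acid; 3 methyl 7-(allyloxy)-2,2-diphenyl-1,3-benzodioxole-5-carboxylate
Product: 8 1-[7-(allyloxy)-2,2-diphenyl-1,3-benzodioxol-5-yl]-2-[3-(tert-butyldimethylsilyloxy)phenyl]ethanone, via beta-keto acid 7 (not isolated)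
Conditions: 6 (2 equiv), LiHMDS (4.2 equiv), THF, −78 → 0 °C; then 3, 0 °C → rt; 1 M HCl, rt
Reagents that add atoms: none
Why: Decarboxylative crossed Claisen condensation, in which the lithium enediolate of the arylacetic acid is C-acylated by the methyl ester and the beta-keto acid loses CO2 on acidification to give the deoxybenzoin.

Step 5
Reactants: 8 1-[7-(allyloxy)-2,2-diphenyl-1,3-benzodioxol-5-yl]-2-[3-(tert-butyldimethylsilyloxy)phenyl]ethanone
Product: 9 (S)-1-[7-(allyloxy)-2,2-diphenyl-1,3-benzodioxol-5-yl]-2-[3-(tert-butyldimethylsilyloxy)phenyl]ethanol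
Conditions: RuCl[(S,S)-TsDPEN](p-cymene) (1 mol%), HCO2H–Et3N (5:2), DMF, 40 °C
Reagents that add atoms: none
Why: Noyori–Ikariya asymmetric transfer hydrogenation, in which the conjugated ring A takes the CH/π-stabilised position under the η6-arene of the six-membered Ru–H/N–H transition state, so the (S,S)-catalyst should deliver hydride to the Re face and set the (S)-carbinol as with other aryl benzyl ketones.

Step 6
Reactants: 9 (S)-1-[7-(allyloxy)-2,2-diphenyl-1,3-benzodioxol-5-yl]-2-[3-(tert-butyldimethylsilyloxy)phenyl]ethanol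
Product: 10 (S)-bis-silyl ether (9 with the secondary OH as OTBS)
Conditions: TBSCl, imidazole, DMF, rt
Reagents that add atoms: tert-butyldimethylsilyl chloride, CC(C)(C)[Si](C)(C)Cl
Why: Standard silylation of the secondary benzylic alcohol, which protects the stereocentre from ionisation, acylation and deprotonation in all later steps.

Step 7
Reactants: 11 2-fluoro-3-hydroxybenzaldehyde
Product: 12 3-(benzyloxy)-2-fluorobenzaldehyde
Conditions: BnBr, K2CO3, DMF, rt
Reagents that add atoms: benzyl bromide, BrCc1ccccc1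
Why: Williamson benzylation of the phenol gives an ether that survives organolithium and zinc chemistry and falls in the final hydrogenolysis.

Step 8
Reactants: 10 (S)-bis-silyl ether; 12 3-(benzyloxy)-2-fluorobenzaldehyde
Product: 14 (S)-3-(benzyloxy)-2-{3-[2-(7-allyloxy-2,2-diphenyl-1,3-benzodioxol-5-yl)-2-(tert-butyldimethylsilyloxy)ethyl]phenoxy}benzaldehyde, via ring-D phenol 13 (not isolated)
Conditions: Cs2CO3, DMF–H2O (20:1), rt; then 12, 90 °C
Reagents that add atoms: none
Why: Carbonate in wet DMF cleaves the aryl silyl ether but not the alkyl one, and the freed phenoxide displaces the fluoride activated by the ortho formyl group by SNAr (addition–elimination through a Meisenheimer complex), which forms the C–O–D diaryl ether.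

Step 9
Reactants: 14 (S)-diaryl ether aldehyde
Product: 15 (S)-ring-C benzylic alcohol (14 with CH2OH in place of CHO)
Conditions: NaBH4, THF–MeOH, 0 °C
Reagents that add atoms: none
Why: Chemoselective borohydride reduction of the aldehyde, whose activating role ended with the SNAr, to the benzylic alcohol that will later carry the zinc.

Step 10
Reactants: 15 (S)-ring-C benzylic alcohol with ring-A allyl ether
Product: 16 (S)-ring-A phenol (15 with OH in place of O-allyl)
Conditions: Pd(PPh3)4 (5 mol%), morpholine, THF, rt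
Reagents that add atoms: none
Why: Tsuji–Trost deallylation, in which Pd(0) ionises the aryl allyl ether to a π-allyl complex that morpholine traps, which frees only the ring-A phenol.

Step 11
Reactants: 16 (S)-ring-A phenol
Product: 17 (S)-ring-A (E)-1,2-dichlorovinyl ether
Conditions: Cl2C=CHCl, K2CO3, DMF, 70 °C
Reagents that add atoms: trichloroethylene, ClC=C(Cl)Cl
Why: Carbonate generates dichloroacetylene from trichloroethylene and the phenoxide adds to it in anti fashion to give the (E)-1,2-dichlorovinyl ether, the known precursor of ynol ethers, while the neutral benzylic alcohol is not ionised by carbonate and stays out.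

Step 12
Reactants: 17 (S)-ring-A (E)-1,2-dichlorovinyl ether
Product: 19 (S)-ring-A ethynyl ether with free ring-C CH2OH, via dilithio acetylide alkoxide 18 (not isolated)
Conditions: n-BuLi (3.1 equiv), THF, −78 °C; sat. aq. NH4Cl, −78 °C → rt
Reagents that add atoms: none
Why: Greene-type ynol ether synthesis, in which butyllithium first forms the alkoxide, then removes the vinyl proton with loss of chloride to the chloroalkynyl ether, lithium–chlorine exchange gives the lithium aryloxyacetylide, and cold protonation gives the terminal ethynyl ether.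

Step 13
Reactants: 19 (S)-ring-A ethynyl ether with ring-C CH2OH
Product: 20 (S)-ring-C benzylic chloride (19 with CH2Cl in place of CH2OH)
Conditions: MsCl, LiCl, 2,4,6-collidine, DMF, 0 °C
Reagents that add atoms: lithium chloride, [Li+].[Cl-]; methanesulfonyl chloride, CS(=O)(=O)Cl (chloride only)
Why: Collington–Meyers chlorination, in which the primary benzylic mesylate formed under weakly basic, non-acidic conditions is displaced by chloride in an SN2 step, conditions under which the acid-sensitive ynol ether and the silyl ether should persist.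

Step 14
Reactants: 21 coumalic acid
Product: 22 coumaloyl chloride (2-oxo-2H-pyran-5-carbonyl chloride)
Conditions: (COCl)2, DMF (cat.), CH2Cl2, 0 °C → rt
Reagents that add atoms: oxalyl chloride, ClC(=O)C(Cl)=O
Why: Acid chloride formation through the Vilsmeier-type chloroiminium catalyst, a known conversion of coumalic acid that leaves the pyrone ring intact.

Step 15
Reactants: 20 (S)-ring-C benzylic chloride; 22 coumaloyl chloride
Product: 24 open-chain (S)-silyl ether carrying the ring-C CH2–C(=O)–(2-oxo-2H-pyran-5-yl) ketone at one end and the ring-A ethynyl ether at the other, via benzylzinc chloride 23 (not isolated)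
Conditions: Zn dust, LiCl, THF, 25 °C; then 22, Pd(PPh3)4 (5 mol%), THF, 0 °C; kept cold and dilute, used at once
Reagents that add atoms: none
Why: LiCl-assisted zinc insertion into the benzylic C–Cl bond followed by Pd-catalysed Negishi acylation with the acid chloride; the benzylzinc is too weak a base and nucleophile to attack the acetylenic C–H, the lactone or pyrone C6 at a useful rate, so the ketone should form without touching either cycloaddition partner.

Step 16
Reactants: 24 open-chain (S)-coumaloyl ketone ethynyl ether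
Product: 26 (S)-macrocyclic ketone (18-membered ring with the new para-phenylene ring B next to the C=O), via bicyclic lactone cycloadduct 25 (not isolated)
Conditions: syringe-pump addition over 12 h into PhMe (final 1 mM), BHT (cat.), 2,6-lutidine (0.1 equiv), 110 °C (o-xylene, 140 °C if slow)
Reagents that add atoms: none
Why: Proposed new method: the electron-rich aryloxyacetylene (largest HOMO coefficient at the terminal CH) and the electron-poor 5-acyl-2-pyrone (largest LUMO coefficient at C6, which is β to the ketone and the vinylogous acceptor of the lactone) combine in an inverse-electron-demand [4+2] addition across pyrone C3 and C6 to give the bridged lactone 25, which expels CO2 by retro-[4+2] and aromatises irreversibly. The closest known reaction is the intermolecular Diels–Alder/decarboxylation of coumalate-type 2-pyrones with ynamines, ynol ethers and ketene acetals, which gives para-donor-substituted benzoates; here it is run end to end within one molecule. Ring B closes as a six-membered carbocycle by the cycloaddition itself, and the 18-membered ring closes in the same event because diene and dienophile are the two chain termini (a tether-linked, macrocyclising cycloaddition). No stereocentre is created, since both bridgeheads of 25 become sp2 on CO2 loss and the (S)-silyloxy carbon is a spectator. The step needs para orientation (terminal alkyne carbon to C6, oxygen-bearing carbon to C3) and ring closure instead of oligomerisation; the first should be secured by the matched polarisation of ynol ether and 5-acylpyrone, the second by slow addition at 1 mM, while aromatisation and gas loss pay for the strain of the para-bridged ring.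

Step 17
Reactants: 26 (S)-macrocyclic ketone
Product: 27 (S)-macrocyclic tosylhydrazone
Conditions: TsNHNH2, AcOH (cat.), EtOH–THF, 60 °C
Reagents that add atoms: p-toluenesulfonyl hydrazide, Cc1ccc(cc1)S(=O)(=O)NN
Why: Condensation of the aryl ketone with tosylhydrazide under mild acid catalysis gives the tosylhydrazone, which activates the carbonyl carbon for reductive removal.

Step 18
Reactants: 27 (S)-macrocyclic tosylhydrazone
Product: 28 (S)-macrocyclic bibenzyl with silyl ether, benzyl ether and ketal in place
Conditions: catecholborane, CHCl3, 0 °C → rt; NaOAc·3H2O, reflux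
Reagents that add atoms: none
Why: Kabalka variant of the Caglioti tosylhydrazone reduction, in which catecholborane adds to the C=N bond, acetate triggers loss of sulfinate and the diazene loses N2 to leave the CH2 group under conditions that spare silyl ether, ketal and benzyl ether.

Step 19
Reactants: 28 (S)-macrocyclic bibenzyl silyl ether
Product: 29 (S)-macrocyclic carbinol with benzyl ether and ketal in place
Conditions: TBAF, THF, 0 °C → rt
Reagents that add atoms: none
Why: Fluoride-induced cleavage of the Si–O bond frees the secondary alcohol with retention, since the C–O bond of the stereocentre is not involved.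

Step 20
Reactants: 29 (S)-macrocyclic carbinol
Product: 30 target CNP0333307.1
Conditions: H2 (1 atm), Pd(OH)2/C, THF–MeOH, rt, stopped when O-debenzylation is complete
Reagents that add atoms: none
Why: Catalytic hydrogenolysis cleaves the O-benzyl bond and the doubly benzylic C–O bonds of the diphenylmethylene ketal much faster than the C–O bond of a secondary carbinol under neutral conditions, so all four phenols should be freed and the (S)-centre kept.

**Compound list**
1 | methyl gallate | COC(=O)c1cc(O)c(O)c(O)c1 | starting material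
2 | methyl 7-hydroxy-2,2-diphenyl-1,3-benzodioxole-5-carboxylate | COC(=O)c1cc(O)c2OC(c3ccccc3)(c3ccccc3)Oc2c1 | intermediate
3 | methyl 7-(allyloxy)-2,2-diphenyl-1,3-benzodioxole-5-carboxylate | COC(=O)c1cc(OCC=C)c2OC(c3ccccc3)(c3ccccc3)Oc2c1 | intermediate
4 | 3-hydroxyphenylacetic acid | OC(=O)Cc1cccc(O)c1 | starting material
5 | tert-butyldimethylsilyl [3-(tert-butyldimethylsilyloxy)phenyl]acetate | CC(C)(C)[Si](C)(C)OC(=O)Cc1cccc(O[Si](C)(C)C(C)(C)C)c1 | intermediate (not isolated)
6 | [3-(tert-butyldimethylsilyloxy)phenyl]acetic acid | OC(=O)Cc1cccc(O[Si](C)(C)C(C)(C)C)c1 | intermediate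
7 | beta-keto acid from 6 and 3 | OC(=O)C(C(=O)c1cc(OCC=C)c2OC(c3ccccc3)(c3ccccc3)Oc2c1)c1cccc(O[Si](C)(C)C(C)(C)C)c1 | intermediate (not isolated)
8 | 1-[7-(allyloxy)-2,2-diphenyl-1,3-benzodioxol-5-yl]-2-[3-(tert-butyldimethylsilyloxy)phenyl]ethanone | O=C(Cc1cccc(O[Si](C)(C)C(C)(C)C)c1)c1cc(OCC=C)c2OC(c3ccccc3)(c3ccccc3)Oc2c1 | intermediate
9 | (S)-1-[7-(allyloxy)-2,2-diphenyl-1,3-benzodioxol-5-yl]-2-[3-(tert-butyldimethylsilyloxy)phenyl]ethanol | O[C@@H](Cc1cccc(O[Si](C)(C)C(C)(C)C)c1)c1cc(OCC=C)c2OC(c3ccccc3)(c3ccccc3)Oc2c1 | intermediate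
10 | (S)-bis-silyl ether of 9 | CC(C)(C)[Si](C)(C)O[C@@H](Cc1cccc(O[Si](C)(C)C(C)(C)C)c1)c1cc(OCC=C)c2OC(c3ccccc3)(c3ccccc3)Oc2c1 | intermediate
11 | 2-fluoro-3-hydroxybenzaldehyde | O=Cc1cccc(O)c1F | starting material
12 | 3-(benzyloxy)-2-fluorobenzaldehyde | O=Cc1cccc(OCc2ccccc2)c1F | intermediate
13 | (S)-ring-D phenol (10 without the aryl silyl group) | CC(C)(C)[Si](C)(C)O[C@@H](Cc1cccc(O)c1)c1cc(OCC=C)c2OC(c3ccccc3)(c3ccccc3)Oc2c1 | intermediate (not isolated)
14 | (S)-3-(benzyloxy)-2-{3-[2-(7-allyloxy-2,2-diphenyl-1,3-benzodioxol-5-yl)-2-(tert-butyldimethylsilyloxy)ethyl]phenoxy}benzaldehyde | CC(C)(C)[Si](C)(C)O[C@@H](Cc1cccc(Oc2c(C=O)cccc2OCc2ccccc2)c1)c1cc(OCC=C)c2OC(c3ccccc3)(c3ccccc3)Oc2c1 | intermediate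
15 | (S)-ring-C benzylic alcohol (14 with CH2OH for CHO) | CC(C)(C)[Si](C)(C)O[C@@H](Cc1cccc(Oc2c(CO)cccc2OCc2ccccc2)c1)c1cc(OCC=C)c2OC(c3ccccc3)(c3ccccc3)Oc2c1 | intermediate
16 | (S)-ring-A phenol (15 without allyl) | CC(C)(C)[Si](C)(C)O[C@@H](Cc1cccc(Oc2c(CO)cccc2OCc2ccccc2)c1)c1cc(O)c2OC(c3ccccc3)(c3ccccc3)Oc2c1 | intermediate
17 | (S)-ring-A (E)-1,2-dichlorovinyl ether | CC(C)(C)[Si](C)(C)O[C@@H](Cc1cccc(Oc2c(CO)cccc2OCc2ccccc2)c1)c1cc(O/C(Cl)=C\Cl)c2OC(c3ccccc3)(c3ccccc3)Oc2c1 | intermediate
18 | (S)-dilithio acetylide alkoxide | CC(C)(C)[Si](C)(C)O[C@@H](Cc1cccc(Oc2c(CO[Li])cccc2OCc2ccccc2)c1)c1cc(OC#C[Li])c2OC(c3ccccc3)(c3ccccc3)Oc2c1 | intermediate (not isolated)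
19 | (S)-ring-A ethynyl ether with ring-C CH2OH | CC(C)(C)[Si](C)(C)O[C@@H](Cc1cccc(Oc2c(CO)cccc2OCc2ccccc2)c1)c1cc(OC#C)c2OC(c3ccccc3)(c3ccccc3)Oc2c1 | intermediate
20 | (S)-ring-A ethynyl ether with ring-C CH2Cl | CC(C)(C)[Si](C)(C)O[C@@H](Cc1cccc(Oc2c(CCl)cccc2OCc2ccccc2)c1)c1cc(OC#C)c2OC(c3ccccc3)(c3ccccc3)Oc2c1 | intermediate
21 | coumalic acid | OC(=O)c1ccc(=O)oc1 | starting material
22 | coumaloyl chloride | ClC(=O)c1ccc(=O)oc1 | intermediate
23 | (S)-ring-C benzylzinc chloride | CC(C)(C)[Si](C)(C)O[C@@H](Cc1cccc(Oc2c(C[Zn]Cl)cccc2OCc2ccccc2)c1)c1cc(OC#C)c2OC(c3ccccc3)(c3ccccc3)Oc2c1 | intermediate (not isolated)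
24 | open-chain (S)-silyl ether with coumaloyl ketone and ring-A ethynyl ether | CC(C)(C)[Si](C)(C)O[C@@H](Cc1cccc(Oc2c(CC(=O)c3ccc(=O)oc3)cccc2OCc2ccccc2)c1)c1cc(OC#C)c2OC(c3ccccc3)(c3ccccc3)Oc2c1 | intermediate
25 | macrocyclic 2-oxabicyclo[2.2.2]octadienone cycloadduct | CC(C)(C)[Si](C)(C)O[C@H]1Cc2cccc(c2)Oc2c(cccc2OCc2ccccc2)CC(=O)C2=CC3C(=O)OC2C=C3Oc2cc1cc1OC(c3ccccc3)(c3ccccc3)Oc21 | intermediate (not isolated)
26 | (S)-macrocyclic ketone next to ring B | CC(C)(C)[Si](C)(C)O[C@H]1Cc2cccc(c2)Oc2c(cccc2OCc2ccccc2)CC(=O)c2ccc(cc2)Oc2cc1cc1OC(c3ccccc3)(c3ccccc3)Oc21 | intermediate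
27 | (S)-macrocyclic tosylhydrazone | CC(C)(C)[Si](C)(C)O[C@H]1Cc2cccc(c2)Oc2c(cccc2OCc2ccccc2)CC(=NNS(=O)(=O)c2ccc(C)cc2)c2ccc(cc2)Oc2cc1cc1OC(c3ccccc3)(c3ccccc3)Oc21 | intermediate
28 | (S)-macrocyclic bibenzyl, fully protected | CC(C)(C)[Si](C)(C)O[C@H]1Cc2cccc(c2)Oc2c(cccc2OCc2ccccc2)CCc2ccc(cc2)Oc2cc1cc1OC(c3ccccc3)(c3ccccc3)Oc21 | intermediate
29 | (S)-macrocyclic carbinol, benzyl ether and ketal in place | O[C@H]1Cc2cccc(c2)Oc2c(cccc2OCc2ccccc2)CCc2ccc(cc2)Oc2cc1cc1OC(c3ccccc3)(c3ccccc3)Oc21 | intermediate
30 | CNP0333307.1, (S)-configured | Oc1cc2cc(c1O)Oc1ccc(cc1)CCc1cccc(O)c1Oc1cccc(c1)C[C@@H]2O | target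

**Totals**
Total step count: 20. Longest linear sequence: 17 steps (1, 2, 4–6, 8–13, 15–20, from methyl gallate).

**Steps most likely to fail**

Step 16. Chain-to-chain cycloaddition may outrun ring closure, the aryloxyacetylene may decay or be hydrated before it reacts, or closure may run through the ketone oxygen (hetero-Diels–Alder) or with meta orientation. The fallback uses known chemistry only and sets out from 16. SNAr with 4-fluorobenzaldehyde (K2CO3, DMF, 110 °C) should give the ring-A 4-formylphenyl ether F1. MsCl/LiCl/collidine should give the benzylic chloride F2, and PPh3 in hot toluene the phosphonium chloride F3. Slow addition of F3 to NaOMe in CH2Cl2–MeOH at high dilution should close the 18-membered ring by intramolecular Wittig reaction to the macrocyclic stilbene F4 (E/Z mixture), the ring closure established for bis(bibenzyl) ethers. Diimide (TsNHNH2, NaOAc, aqueous DME, reflux) should saturate the stilbene, and the sequence rejoins the route at 28.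

Step 15. The benzylic C–Zn bond may be protonated by the acetylenic C–H, the acid chloride may acylate the electron-rich alkyne, the zinc reagent may add to pyrone C6, or the product may begin to cycloadd while concentrated. The fallback masks the alkyne terminus and sets out from 17. n-BuLi as in step 12 followed by Me3SiCl should give the O,C-bis(trimethylsilyl) derivative F5, whose O–Si bond is cleaved by citric acid in MeOH at 0 °C to give the trimethylsilylethynyl ether alcohol F6. Chlorination as in step 13 should give the chloride F7; zinc insertion the benzylzinc chloride F8; and Pd-catalysed acylation with 22 the C-silylated coumaloyl ketone F9. Buffered fluoride (TBAF–AcOH 1:1, THF, −20 °C) should remove the alkynyl silyl group and return to the route at 24.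

Step 18. Hydrazone formation at the hindered macrocyclic aryl ketone may stay incomplete, or the diazene may collapse by elimination to the stilbene instead of giving the CH2 group. The fallback goes through the alcohol and sets out from 26. NaBH4 (THF–MeOH, 0 °C) should give the secondary benzylic alcohol F10 (either epimer serves). 1,1'-Thiocarbonyldiimidazole with DMAP should give the imidazole-1-carbothioate F11. Barton–McCombie reduction (Bu3SnH, AIBN, PhMe, 90 °C) should remove the oxygen and return to the route at 28.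

**Further compounds**
F1 | step 16 | (S)-ring-A 4-formylphenyl ether with ring-C CH2OH | CC(C)(C)[Si](C)(C)O[C@@H](Cc1cccc(Oc2c(CO)cccc2OCc2ccccc2)c1)c1cc(Oc2ccc(C=O)cc2)c2OC(c3ccccc3)(c3ccccc3)Oc2c1
F2 | step 16 | (S)-ring-A 4-formylphenyl ether with ring-C CH2Cl | CC(C)(C)[Si](C)(C)O[C@@H](Cc1cccc(Oc2c(CCl)cccc2OCc2ccccc2)c1)c1cc(Oc2ccc(C=O)cc2)c2OC(c3ccccc3)(c3ccccc3)Oc2c1
F3 | step 16 | (S)-ring-C benzyltriphenylphosphonium chloride with ring-B aldehyde | CC(C)(C)[Si](C)(C)O[C@@H](Cc1cccc(Oc2c(C[P+](c3ccccc3)(c3ccccc3)c3ccccc3)cccc2OCc2ccccc2)c1)c1cc(Oc2ccc(C=O)cc2)c2OC(c3ccccc3)(c3ccccc3)Oc2c1.[Cl-]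
F4 | step 16 | (S)-macrocyclic stilbene (E/Z mixture) | CC(C)(C)[Si](C)(C)O[C@H]1Cc2cccc(c2)Oc2c(cccc2OCc2ccccc2)C=Cc2ccc(cc2)Oc2cc1cc1OC(c3ccccc3)(c3ccccc3)Oc21
F5 | step 15 | (S)-O,C-bis(trimethylsilyl) derivative (ring-C CH2OSiMe3, ring-A OC≡CSiMe3) | CC(C)(C)[Si](C)(C)O[C@@H](Cc1cccc(Oc2c(CO[Si](C)(C)C)cccc2OCc2ccccc2)c1)c1cc(OC#C[Si](C)(C)C)c2OC(c3ccccc3)(c3ccccc3)Oc2c1
F6 | step 15 | (S)-trimethylsilylethynyl ether with ring-C CH2OH | CC(C)(C)[Si](C)(C)O[C@@H](Cc1cccc(Oc2c(CO)cccc2OCc2ccccc2)c1)c1cc(OC#C[Si](C)(C)C)c2OC(c3ccccc3)(c3ccccc3)Oc2c1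
F7 | step 15 | (S)-trimethylsilylethynyl ether with ring-C CH2Cl | CC(C)(C)[Si](C)(C)O[C@@H](Cc1cccc(Oc2c(CCl)cccc2OCc2ccccc2)c1)c1cc(OC#C[Si](C)(C)C)c2OC(c3ccccc3)(c3ccccc3)Oc2c1
F8 | step 15 | (S)-trimethylsilylethynyl ether ring-C benzylzinc chloride | CC(C)(C)[Si](C)(C)O[C@@H](Cc1cccc(Oc2c(C[Zn]Cl)cccc2OCc2ccccc2)c1)c1cc(OC#C[Si](C)(C)C)c2OC(c3ccccc3)(c3ccccc3)Oc2c1
F9 | step 15 | (S)-coumaloyl ketone with ring-A trimethylsilylethynyl ether | CC(C)(C)[Si](C)(C)O[C@@H](Cc1cccc(Oc2c(CC(=O)c3ccc(=O)oc3)cccc2OCc2ccccc2)c1)c1cc(OC#C[Si](C)(C)C)c2OC(c3ccccc3)(c3ccccc3)Oc2c1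
F10 | step 18 | (S)-macrocyclic secondary alcohol next to ring B (epimer mixture at the new carbinol) | CC(C)(C)[Si](C)(C)O[C@H]1Cc2cccc(c2)Oc2c(cccc2OCc2ccccc2)CC(O)c2ccc(cc2)Oc2cc1cc1OC(c3ccccc3)(c3ccccc3)Oc21
F11 | step 18 | (S)-macrocyclic O-alkyl imidazole-1-carbothioate | CC(C)(C)[Si](C)(C)O[C@H]1Cc2cccc(c2)Oc2c(cccc2OCc2ccccc2)CC(OC(=S)n2ccnc2)c2ccc(cc2)Oc2cc1cc1OC(c3ccccc3)(c3ccccc3)Oc21
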